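## The problem

Compound 23 is a methylene-bridged pair of acylphloroglucinols. Ring A carries a pentanoyl group at C1, hydroxyls at C2 and C6, a methyl at C3 and a methoxy at C4. Ring B carries hydroxyls at C2', C4' and C6', a methyl at C3' and a butanoyl group at C5'. C5 and C1' are joined through one CH2.

Both rings are hexasubstituted, so every bond to either ring is made at a crowded position. The molecule has no stereocentre; the difficulty is constitutional. Exactly one of six oxygens (O4) is methylated, the two acyl chains differ, and the diarylmethane is unsymmetrical, so it cannot be made cleanly by joining two similar phenols through a one-carbon unit.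

The free polyphenol is air-sensitive in base, and the doubly activated CH2 bridge can cleave or exchange in strong acid or base, so the last steps must be mild. Both aryl ketones are enolisable, which matters whenever a strong base is used. The O4 methyl ether has no neighbouring carbonyl, whereas the ring B oxygens that must be freed either lie beside the C5' ketone or can carry silicon; this is the only handle for the final deprotection.

Ring B can be built from acyclic and alicyclic pieces because its oxygen and carbon substituents alternate. C2'(O)–C3'(Me)–C4'(O) is the pattern of 2-methylcyclohexane-1,3-dione (8), C1' is its α'-carbon, and C5'(acyl)–C6'(O) is the pattern of an acyl alkoxyalkyne.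

## Retrosynthesis

**23 from 22 (O–Si bonds at O2' and O4').** The two ring B silyl ethers are removed last with buffered fluoride, the mildest way to release the polyphenol. Compound 22 differs from the target only by these groups.

**22 from 21 (two benzyl ethers on ring A, methyl ether at O6').** A chelating boron halide removes both ring A benzyl groups and the O6' methyl group in one operation. This is where the protecting-group pattern had to be thought through. Such a Lewis acid cleaves an alkyl ether beside a ketone only while the carbonyl is free to deliver it; once a phenol on the other flank is released, the carbonyl is locked in a boron chelate and the second ether stays. Two alkyl ethers flanking C5' would therefore stall after one cleavage, and forcing conditions would endanger the O4 methyl ether. The remedy is to give O4' a bulky silyl group, which is a poor donor, inert to the boron halide, and later removed by fluoride. O6' is made a methyl ether, the fastest-cleaving primary ether under chelation. O4, with no donor neighbour, is untouched.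

**21 from diene 13 and ynone 18 (C1'–C6' and C4'–C5').** This is the Alder–Rickert disconnection: ring B is opened across these two bonds and a two-carbon bridge is put back between C1' and C4'. It is preferred over building ring B from a preformed phenol because it places all six substituents with one regiochemical decision, governed by the polarity of both partners. The precursors are a cyclohexadiene and a six-carbon ynone. The forward reaction must pair the crowded, doubly oxygenated diene with a donor-substituted (hence sluggish) ynone, then expel the bridge as a gaseous alkene. A methyl ynol ether is chosen over the ethyl ether because it has no β-hydrogen and so cannot fragment to a ketene on heating. Because ring A's ketone is silylated in 13, the acidic work-up of this step returns it.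

**13 from 11 (two O–Si bonds).** Kinetic deprotonation at the α'-carbon of enone 11 and O-silylation give the diene. The ring A ketone is more acidic than the enone and will be deprotonated as well, so both enolates are silylated deliberately. The ring A silyl enol ether is a spectator, which saves a protection–deprotection sequence for that ketone.

**11 from 9 and bromide 7 (CH2–C1').** The bridge is attached while C1' is still an enolate carbon. One partner is only a nucleophile and the other only an electrophile, so no mixed coupling of two phenols can arise. The alternative cut at C5–CH2 would require ring A as the nucleophile and offers no such control. The forward step needs kinetic α'-regiochemistry and a bromide reactive enough to be consumed before proton transfer from its own ketone; the 2,4,6-trioxygenated benzylic bromide 7 meets this.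

**9 from 8 (O–Si).** O-silylation of dione 8 gives vinylogous silyl ester 9 in one step, and the silicon group is the one required at O4' three disconnections earlier.

**7 back to 1 (ring A).** Bromide 7 comes from alcohol 6, and 6 from aldehyde 5 by reduction. Compound 5 is the dibenzyl ether of 4, and 4 arises by formylation of 3 at its only free ring carbon. Compound 3 is obtained from 2 by methylating the one hydroxyl not hydrogen-bonded to the ketone, and 2 by C-acylation of 2,4,6-trihydroxytoluene (1). The order matters: acylation first creates the hydrogen bonds that single out O4, and formylation precedes benzylation because it needs a free phenol.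

**18 from 17, and 17 from 14 and 15 (C–C bond to the carbinol carbon).** The ynone is the oxidation product of propargylic alcohol 17. This is made by adding the alkoxyacetylide generated from chloroacetal 14 to butanal (15). Both are bulk chemicals.

## Roads not taken

**Alternative 1:** The cut runs through ring A: C3–C4 and C1–C2 are opened, with C4–C5 broken and re-formed on the way. This leads back to 3-ethoxycyclobutenone A1, which carries the ring B benzyl group at C4, and to siloxyalkyne A2.

- Forward step: heating A1 opens it to a vinylketene, which adds A2 in a (2+2) sense. Four-electron opening and six-electron closure then give phenol A3, with O4 as the only free hydroxyl, O2 a silyl ether and O6 an ethyl ether.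
- Merit: methylation of O4 needs no selectivity at all. In this respect the road is better than the chosen plan, which relies in step 2 on O4–H being the only hydroxyl of 2 not tied to the ketone.
- Weak points:
  - A3 has hydrogen at C1, so the pentanoyl group must be introduced late, by acid-mediated acylation of an acid-sensitive diarylmethane or by metalation next to ring B's ketone.
  - The O6 ethyl ether must then be cleaved beside the new ketone while the O4 methyl ether survives.
  - Ring B must first be made as a hexasubstituted tribenzylated benzylic electrophile, by a sequence as long as steps 1–6, and joined to a cyclobutenone enolate in the presence of its own enolisable ketone.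
- Comparison: I estimate it at about four steps longer. Against its clean O4 differentiation the chosen plan sets a well-precedented para-selective methylation at the second, cheapest step, and it carries both acyl groups from the start.

**Alternative 2:** All of ring B is cut into three alkynes, forming C1'–C2', C3'–C4' and C5'–C6'. The precursors are the silicon-tethered diyne A4 (a propargylic silane bearing ring A, linked through Si–O to a propynyl ynol unit) and ynone A5.

- Forward step: a cationic monovalent rhodium–bisphosphine catalyst would join them to the racemic benzoxasilole A6. The tether would later be removed by Si–O cleavage and protodesilylation at the bridge carbon.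
- Merit: it is the most convergent road. All six substituents of ring B are set in one catalytic step at moderate temperature, and the tether fixes the relative orientation of two of the three alkynes. On convergence it beats the chosen plan.
- Weak points:
  - All three partners are ynol-type alkynes, a combination without close precedent.
  - The untethered ynone A5 can insert in two orientations, and only one gives the required pattern.
  - A4 combines two hydrolytically fragile ynol functions with an enolisable ketone and would itself take many steps.
  - A6 still carries two ethyl ethers flanking the ketone, the arrangement that resists clean cleavage.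
- Comparison: the chosen plan has a longer linear sequence, but its regiochemistry follows from the matched polarity of diene and ynone, and its reaction type is established.

**Alternative 3:** Ring A is cut at C1–C6 and unfolded to pyrone A7, a 4-methoxy-5-methyl-6-(2-oxohexyl)-2-pyrone bearing the ring B benzyl group at C3.

- Forward step: a magnesium alkoxide in the corresponding alcohol opens the lactone. The diketone carbanion (future C1) attacks the liberated ester carbon (future C6) in a Claisen-type closure, giving A8 with ring A in its final form and ring B as tribenzyl ether.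
- Merit: the O4 methyl group comes from the pyrone methoxy, O2–H and O6–H emerge free, and a single hydrogenolysis of A8 would finish the synthesis. This endgame is milder than the Lewis-acid step of the chosen plan and in that respect better.
- Weak points:
  - A7 is a fully substituted pyrone. Its C3 benzylation and the side-chain acylation at the 6-methyl position need strong bases in the presence of ring B's enolisable ketone.
  - Ring B must again be prepared separately in benzylated, benzylic-electrophile form.
  - The ring closure competes with aldol-type cyclisation to a resorcylate.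
- Comparison: the step count is at best equal. The chosen plan accepts one chelation-controlled deprotection but builds ring B from a dione and an ynone, so it does not have to make a second hexasubstituted arene by classical means.

Key step: step 12

Assumption: the target has no stereocentre. Compounds 11, 17 and 19 have stereocentres that are destroyed later, so they are used as racemates and drawn without configuration. The enol ether of 12, 13, 19 and 20 is drawn Z, the geometry expected from an amide base; it has no consequence.

## Route

Step 1
Reactants: 1 2,4,6-trihydroxytoluene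
Product: 2 1-(2,4,6-trihydroxy-3-methylphenyl)pentan-1-one
Conditions: pentanoyl chloride, AlCl3 (3.5 equiv), PhNO2–CH2Cl2, 0 °C → rt; aq. HCl
Reagents that add atoms: pentanoyl chloride, CCCCC(=O)Cl
Why: Friedel–Crafts C-acylation of a phloroglucinol; the two free ring positions of 1 are equivalent and the first acyl group deactivates the ring against a second.

Step 2
Reactants: 2 1-(2,4,6-trihydroxy-3-methylphenyl)pentan-1-one
Product: 3 1-(2,6-dihydroxy-4-methoxy-3-methylphenyl)pentan-1-one
Conditions: Me2SO4 (1.0 equiv), K2CO3 (1.0 equiv), acetone, rt
Reagents that add atoms: dimethyl sulfate, COS(=O)(=O)OC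
Why: Williamson O-methylation; O2–H and O6–H are hydrogen-bonded to the ketone, so the para hydroxyl O4–H is the most acidic and the one alkylated by a single equivalent.

Step 3
Reactants: 3 1-(2,6-dihydroxy-4-methoxy-3-methylphenyl)pentan-1-one
Product: 4 2,4-dihydroxy-6-methoxy-5-methyl-3-pentanoylbenzaldehyde
Conditions: Cl2CHOMe, TiCl4, CH2Cl2, −78 → 0 °C; aq. HCl
Reagents that add atoms: dichloromethyl methyl ether, COC(Cl)Cl; water, O
Why: Rieche formylation directed by the titanium phenoxide; C5 is the only unsubstituted ring carbon and lies ortho to O6–H.

Step 4
Reactants: 4 2,4-dihydroxy-6-methoxy-5-methyl-3-pentanoylbenzaldehyde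
Product: 5 2,4-bis(benzyloxy)-6-methoxy-5-methyl-3-pentanoylbenzaldehyde
Conditions: BnBr (2.5 equiv), K2CO3, n-Bu4NI (cat.), DMF, 60 °C
Reagents that add atoms: benzyl bromide, BrCc1ccccc1
Why: Williamson benzylation of the two chelated phenols; warm DMF overcomes the hydrogen bonds and favours O- over C-alkylation.

Step 5
Reactants: 5 2,4-bis(benzyloxy)-6-methoxy-5-methyl-3-pentanoylbenzaldehyde
Product: 6 1-[2,6-bis(benzyloxy)-3-(hydroxymethyl)-4-methoxy-5-methylphenyl]pentan-1-one
Conditions: NaBH4 (0.6 equiv), THF–MeOH, 0 °C
Reagents that add atoms: none
Why: Chemoselective borohydride reduction; the aldehyde is far more electrophilic than the ketone, which is twisted out of conjugation and shielded by two ortho benzyloxy groups.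

Step 6
Reactants: 6 1-[2,6-bis(benzyloxy)-3-(hydroxymethyl)-4-methoxy-5-methylphenyl]pentan-1-one
Product: 7 1-[2,6-bis(benzyloxy)-3-(bromomethyl)-4-methoxy-5-methylphenyl]pentan-1-one
Conditions: CBr4, PPh3, CH2Cl2, 0 °C; used crude
Reagents that add atoms: tetrabromomethane, BrC(Br)(Br)Br
Why: Appel bromination under neutral conditions; the ring has no free position, so the very reactive trialkoxybenzyl bromide cannot alkylate itself.

Step 7
Reactants: 8 2-methylcyclohexane-1,3-dione
Product: 9 2-methyl-3-(triisopropylsilyloxy)cyclohex-2-en-1-one
Conditions: TIPSOTf, Et3N, CH2Cl2, 0 °C → rt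
Reagents that add atoms: triisopropylsilyl trifluoromethanesulfonate, CC(C)[Si](C(C)C)(C(C)C)OS(=O)(=O)C(F)(F)F
Why: O-silylation of the enol of a cyclic 1,3-dione gives the vinylogous silyl ester; the bulky silyl group makes it robust enough to handle.

Step 8
Reactants: 9 2-methyl-3-(triisopropylsilyloxy)cyclohex-2-en-1-one; 7 1-[2,6-bis(benzyloxy)-3-(bromomethyl)-4-methoxy-5-methylphenyl]pentan-1-one
Product: 11 6-{[2,4-bis(benzyloxy)-6-methoxy-5-methyl-3-pentanoylphenyl]methyl}-2-methyl-3-(triisopropylsilyloxy)cyclohex-2-en-1-one (racemic), via lithium dienolate 10 (not isolated)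
Conditions: LiN(iPr)2 (1.05 equiv), THF, −78 °C; then 7 (0.9 equiv), −78 → −40 °C
Reagents that add atoms: none
Why: Stork–Danheiser-type kinetic α'-deprotonation of a vinylogous ester and C-alkylation; the activated benzylic bromide should react at −78 °C faster than the enolate can abstract a proton from the ring A ketone. The new stereocentre at C6 is racemic and is removed in step 9.

Step 9
Reactants: 11 6-{[2,4-bis(benzyloxy)-6-methoxy-5-methyl-3-pentanoylphenyl]methyl}-2-methyl-3-(triisopropylsilyloxy)cyclohex-2-en-1-one
Product: 13 1-(triisopropylsilyloxy)-2-methyl-3-(tert-butyldimethylsilyloxy)-4-(ring A methyl)cyclohexa-1,3-diene, ring A being 2,4-bis(benzyloxy)-6-methoxy-5-methylphenyl with the pentanoyl group at its C3 masked as the (Z)-tert-butyldimethylsilyl enol ether, via dilithium bis-enolate 12 (not isolated)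
Conditions: LiN(iPr)2 (2.4 equiv), THF, −78 °C; TBSOTf (2.6 equiv), −78 → 0 °C; pentane, Et3N-washed alumina; used directly
Reagents that add atoms: tert-butyldimethylsilyl trifluoromethanesulfonate, CC(C)(C)[Si](C)(C)OS(=O)(=O)C(F)(F)F
Why: Kinetic enolisation and O-silylation; the amide base removes the α'-hydrogen next to the enone carbonyl rather than the γ-hydrogens, and the more acidic ring A ketone is enolised and silylated in the same operation.

Step 10
Reactants: 14 2-chloro-1,1-dimethoxyethane (chloroacetaldehyde dimethyl acetal); 15 butanal
Product: 17 1-methoxyhex-1-yn-3-ol (racemic), via lithium methoxyacetylide 16 (not isolated)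
Conditions: LiNEt2 (3.1 equiv, from n-BuLi and Et2NH), THF, 0 °C; then 15, −78 °C → rt; aq. NH4Cl
Reagents that add atoms: none
Why: Amide-induced double elimination of a chloroacetal to the lithium alkoxyacetylide, then 1,2-addition to an aldehyde; the carbinol stereocentre is racemic and removed in step 11.

Step 11
Reactants: 17 1-methoxyhex-1-yn-3-ol
Product: 18 1-methoxyhex-1-yn-3-one
Conditions: activated MnO2 (excess), CH2Cl2, rt; filtered, stored cold and dry
Reagents that add atoms: none
Why: MnO2 oxidation of a propargylic alcohol; the neutral heterogeneous oxidant avoids acid-triggered Meyer–Schuster rearrangement of the alkoxy-propargylic alcohol.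

Step 12
Reactants: 13 the bis(silyloxy)diene from step 9; 18 1-methoxyhex-1-yn-3-one
Product: 21 target skeleton with O2 and O6 as benzyl ethers, O6' as methyl ether, O4' as triisopropylsilyl ether and O2' as tert-butyldimethylsilyl ether, via bicyclo[2.2.2]octadiene adduct 19 (not isolated), via ring B arene silyl enol ether 20 (not isolated)
Conditions: 18 (2.5 equiv), PhMe, 110 °C; then 170 °C (sealed tube); work-up 1 M HCl–THF, rt
Reagents that add atoms: none
Why: The HOMO of the 1,3-bis(silyloxy)diene 13 and the LUMO of ynone 18 combine in a normal-demand (4+2) cycloaddition, either concerted and asynchronous or stepwise by Mukaiyama–Michael addition and ring closure, to give the bicyclo[2.2.2]octa-2,5-diene 19. On stronger heating 19 loses its CH2–CH2 bridge as ethylene by retro-(4+2) reaction, irreversibly because the benzene ring of 20 is formed; the closest known reaction type is the Alder–Rickert reaction of 1,3-dioxygenated cyclohexa-1,3-dienes with acetylenic ketones and esters. Ring B is thus closed by an intermolecular (4+2) cycloaddition in which both new bonds, C1'–C6' and C4'–C5', form at the diene termini, followed by cycloreversion. No stereocentre appears in the product: the two bridgehead centres of 19 form as a racemate and vanish on aromatisation. The selectivity needed is regiochemical, and it is secured because both silyloxy groups (on C2' and C4') polarise the diene towards C1', which bonds to the methoxy-bearing β-carbon of 18 (C6') and leaves the acyl-bearing carbon C5' to join C4'. The methyl ynol ether has no β-hydrogen and so cannot fragment to a ketene at these temperatures, and its low electrophilicity is offset by the two oxygen donors of the diene. The dilute-acid work-up hydrolyses only the ring A silyl enol ether of 20, since aryl silyl ethers are stable to it, and returns the pentanoyl ketone.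

Step 13
Reactants: 21 the protected dimer from step 12
Product: 22 target skeleton with O4' as triisopropylsilyl ether and O2' as tert-butyldimethylsilyl ether, all other hydroxyls free
Conditions: BCl3 (6 equiv), C6HMe5 (4 equiv), CH2Cl2, −78 → 0 °C; MeOH quench
Reagents that add atoms: none
Why: Lewis-acid debenzylation with a cation scavenger, combined with carbonyl-directed (chelation-controlled) demethylation. The C5' ketone is flanked by a methyl ether and a non-coordinating bulky silyl ether, so boron bridges the carbonyl and O6' and chloride removes that methyl group. The O4 methyl ether has no donor neighbour and should survive; loss of the O2' silyl group here would be harmless.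

Step 14
Reactants: 22 the bis-silyl ether from step 13
Product: 23 1-{3-[(3-butanoyl-2,4,6-trihydroxy-5-methylphenyl)methyl]-2,6-dihydroxy-4-methoxy-5-methylphenyl}pentan-1-one (the target)
Conditions: n-Bu4NF, AcOH (1:1, 3 equiv), THF, 0 °C → rt, degassed
Reagents that add atoms: none
Why: Fluoride desilylation of two aryl silyl ethers; the acetic acid buffer keeps the polyphenol from air oxidation and from base-induced exchange at the CH2 bridge.

## Compound list

1 | 2,4,6-trihydroxytoluene | Cc1c(O)cc(O)cc1O | starting material
2 | 1-(2,4,6-trihydroxy-3-methylphenyl)pentan-1-one | CCCCC(=O)c1c(O)c(C)c(O)cc1O | intermediate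
3 | 1-(2,6-dihydroxy-4-methoxy-3-methylphenyl)pentan-1-one | CCCCC(=O)c1c(O)c(C)c(OC)cc1O | intermediate
4 | 2,4-dihydroxy-6-methoxy-5-methyl-3-pentanoylbenzaldehyde | CCCCC(=O)c1c(O)c(C)c(OC)c(C=O)c1O | intermediate
5 | 2,4-bis(benzyloxy)-6-methoxy-5-methyl-3-pentanoylbenzaldehyde | CCCCC(=O)c1c(OCc2ccccc2)c(C)c(OC)c(C=O)c1OCc1ccccc1 | intermediate
6 | 1-[2,6-bis(benzyloxy)-3-(hydroxymethyl)-4-methoxy-5-methylphenyl]pentan-1-one | CCCCC(=O)c1c(OCc2ccccc2)c(C)c(OC)c(CO)c1OCc1ccccc1 | intermediate
7 | 1-[2,6-bis(benzyloxy)-3-(bromomethyl)-4-methoxy-5-methylphenyl]pentan-1-one | CCCCC(=O)c1c(OCc2ccccc2)c(C)c(OC)c(CBr)c1OCc1ccccc1 | intermediate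
8 | 2-methylcyclohexane-1,3-dione | CC1C(=O)CCCC1=O | starting material
9 | 2-methyl-3-(triisopropylsilyloxy)cyclohex-2-en-1-one | CC1=C(O[Si](C(C)C)(C(C)C)C(C)C)CCCC1=O | intermediate
10 | lithium 6-methyl-5-(triisopropylsilyloxy)cyclohexa-1,5-dien-1-olate (kinetic enolate of 9) | [Li]OC1=CCCC(O[Si](C(C)C)(C(C)C)C(C)C)=C1C | intermediate (not isolated)
11 | 6-{[2,4-bis(benzyloxy)-6-methoxy-5-methyl-3-pentanoylphenyl]methyl}-2-methyl-3-(triisopropylsilyloxy)cyclohex-2-en-1-one, racemic | CCCCC(=O)c1c(OCc2ccccc2)c(C)c(OC)c(CC2CCC(O[Si](C(C)C)(C(C)C)C(C)C)=C(C)C2=O)c1OCc1ccccc1 | intermediate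
12 | dilithium bis-enolate of 11 (cyclohexadienolate and Z enolate of the ring A ketone) | [Li]OC1=C(Cc2c(OC)c(C)c(OCc3ccccc3)c(/C(O[Li])=C/CCC)c2OCc2ccccc2)CCC(O[Si](C(C)C)(C(C)C)C(C)C)=C1C | intermediate (not isolated)
13 | 1-(triisopropylsilyloxy)-2-methyl-3-(tert-butyldimethylsilyloxy)-4-(ring A methyl)cyclohexa-1,3-diene; ring A with O2 and O6 as benzyl ethers and the pentanoyl group as (Z)-tert-butyldimethylsilyl enol ether | CCC/C=C(\O[Si](C)(C)C(C)(C)C)c1c(OCc2ccccc2)c(C)c(OC)c(CC2=C(O[Si](C)(C)C(C)(C)C)C(C)=C(O[Si](C(C)C)(C(C)C)C(C)C)CC2)c1OCc1ccccc1 | intermediate
14 | 2-chloro-1,1-dimethoxyethane | COC(CCl)OC | starting material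
15 | butanal | CCCC=O | starting material
16 | lithium methoxyacetylide | [Li]C#COC | intermediate (not isolated)
17 | 1-methoxyhex-1-yn-3-ol, racemic | CCCC(O)C#COC | intermediate
18 | 1-methoxyhex-1-yn-3-one | CCCC(=O)C#COC | intermediate
19 | bicyclo[2.2.2]octa-2,5-diene adduct of 13 and 18 (bridgeheads C1' with the ring A methyl group and C4' with the triisopropylsilyloxy group), racemic | CCC/C=C(\O[Si](C)(C)C(C)(C)C)c1c(OCc2ccccc2)c(C)c(OC)c(CC23CCC(O[Si](C(C)C)(C(C)C)C(C)C)(C(C)=C2O[Si](C)(C)C(C)(C)C)C(C(=O)CCC)=C3OC)c1OCc1ccccc1 | intermediate (not isolated)
20 | ring B arene with O6' methyl, O4' triisopropylsilyl, O2' tert-butyldimethylsilyl; ring A with O2 and O6 benzyl and the pentanoyl group still as (Z)-silyl enol ether | CCC/C=C(\O[Si](C)(C)C(C)(C)C)c1c(OCc2ccccc2)c(C)c(OC)c(Cc2c(OC)c(C(=O)CCC)c(O[Si](C(C)C)(C(C)C)C(C)C)c(C)c2O[Si](C)(C)C(C)(C)C)c1OCc1ccccc1 | intermediate (not isolated)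
21 | target skeleton with O2 and O6 as benzyl ethers, O6' as methyl ether, O4' as triisopropylsilyl ether, O2' as tert-butyldimethylsilyl ether | CCCCC(=O)c1c(OCc2ccccc2)c(C)c(OC)c(Cc2c(OC)c(C(=O)CCC)c(O[Si](C(C)C)(C(C)C)C(C)C)c(C)c2O[Si](C)(C)C(C)(C)C)c1OCc1ccccc1 | intermediate
22 | target skeleton with O4' as triisopropylsilyl ether and O2' as tert-butyldimethylsilyl ether | CCCCC(=O)c1c(O)c(C)c(OC)c(Cc2c(O)c(C(=O)CCC)c(O[Si](C(C)C)(C(C)C)C(C)C)c(C)c2O[Si](C)(C)C(C)(C)C)c1O | intermediate
23 | 1-{3-[(3-butanoyl-2,4,6-trihydroxy-5-methylphenyl)methyl]-2,6-dihydroxy-4-methoxy-5-methylphenyl}pentan-1-one | CCCCC(=O)c1c(O)c(C)c(OC)c(Cc2c(O)c(C)c(O)c(C(=O)CCC)c2O)c1O | target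

## Step count and risks

Total: 14 steps. Longest linear sequence: 11 steps (1–6, 8, 9, 12, 13, 14). Steps 7 and 10–11 are side branches.

**Step 12 (key step).**
- What may go wrong: the addition may be too slow. The ynone carries a donor and the diene is tetrasubstituted, with a bulky silyloxy group at one bond-forming terminus. Desilylation or thermal isomerisation of the diene and polymerisation of the ynone could then overtake cycloaddition. A second risk is erosion of regiocontrol if the addition turns stepwise and reversible.
- Fallback: give up the ring construction and join the two rings by electrophilic aromatic substitution. It sets out from alcohol 6 and from 1. Acylation of 1 with butanoyl chloride and AlCl3 gives 1-(2,4,6-trihydroxy-3-methylphenyl)butan-1-one F1, which has a single free ring carbon. Acid-catalysed benzylation of F1 with 6 (catalytic TsOH, MeCN, 0 °C) gives the dibenzyl ether of the target F2; one partner is only an electrophile and the other only a nucleophile. Hydrogenolysis (H2, Pd/C, EtOAc) returns to the route at 23.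

**Step 8.**
- What may go wrong: proton transfer from the ring A ketone of 7 or of product 11 to enolate 10, followed by self-alkylation; or O-alkylation by the cation-like bromide.
- Fallback: avoid basic alkylation. It sets out from 9, which is converted with LiN(iPr)2 and TBSOTf into 1-(tert-butyldimethylsilyloxy)-6-methyl-5-(triisopropylsilyloxy)cyclohexa-1,5-diene F3. ZnBr2-promoted alkylation of F3 with 7 (CH2Cl2, −78 °C) is a Lewis-acid alkylation of a silyl enol ether by an ionisable benzylic halide. The unsubstituted diene terminus attacks, the less hindered silyl group is lost, and the route is rejoined at 11.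

**Step 9.**
- What may go wrong: deprotonation at the γ-methylene in place of the hindered tertiary α'-carbon, or incomplete enolisation. The first would give an isomeric diene that extrudes the wrong bridge.
- Fallback: generate the enolate by conjugate reduction. It sets out from enolate 10 (from 9) and aldehyde 5.
  - Aldol addition gives the β-hydroxy ketone F4.
  - Mild acid dehydration (catalytic pyridinium tosylate, PhH) gives the (E)-arylidene enone F5.
  - 1,4-Reduction with LiBH(s-Bu)3 at −78 °C and trapping with TBSOTf gives the diene with free ring A ketone F6.
  - F6 reacts with 18 as in step 12 through the bicyclic adduct F7 and returns to the route at 21.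

**Step 13.**
- What may go wrong: loss of the O4' silyl group before the neighbouring methyl ether is cleaved. The freed phenoxide would then lock the C5' carbonyl in a boron chelate and demethylation would stall. Longer exposure would start to attack the O4 methyl ether and the bridge.
- Fallback: an acetate relay. It sets out from 21.
  - Buffered fluoride gives the 2',4'-diol F8.
  - Acetylation (Ac2O, pyridine) gives the 2',4'-diacetate F9, whose ester oxygens do not engage the ketone.
  - BCl3 with C6HMe5 then removes the two benzyl groups and the O6' methyl group, giving the 2',4'-diacetate of the target F10.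
  - Ammonolysis (NH3, MeOH, 0 °C) returns to the route at 23.

## Further compounds

F1 | step 12 | 1-(2,4,6-trihydroxy-3-methylphenyl)butan-1-one | CCCC(=O)c1c(O)c(C)c(O)cc1O
F2 | step 12 | target with O2 and O6 as benzyl ethers | CCCCC(=O)c1c(OCc2ccccc2)c(C)c(OC)c(Cc2c(O)c(C)c(O)c(C(=O)CCC)c2O)c1OCc1ccccc1
F3 | step 8 | 1-(tert-butyldimethylsilyloxy)-6-methyl-5-(triisopropylsilyloxy)cyclohexa-1,5-diene | CC1=C(O[Si](C(C)C)(C(C)C)C(C)C)CCC=C1O[Si](C)(C)C(C)(C)C
F4 | step 9 | 6-{[2,4-bis(benzyloxy)-6-methoxy-5-methyl-3-pentanoylphenyl](hydroxy)methyl}-2-methyl-3-(triisopropylsilyloxy)cyclohex-2-en-1-one, mixture of diastereomers | CCCCC(=O)c1c(OCc2ccccc2)c(C)c(OC)c(C(O)C2CCC(O[Si](C(C)C)(C(C)C)C(C)C)=C(C)C2=O)c1OCc1ccccc1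
F5 | step 9 | (E)-6-{[2,4-bis(benzyloxy)-6-methoxy-5-methyl-3-pentanoylphenyl]methylidene}-2-methyl-3-(triisopropylsilyloxy)cyclohex-2-en-1-one | CCCCC(=O)c1c(OCc2ccccc2)c(C)c(OC)c(/C=C2\CCC(O[Si](C(C)C)(C(C)C)C(C)C)=C(C)C2=O)c1OCc1ccccc1
F6 | step 9 | diene as 13 but with the ring A pentanoyl ketone free | CCCCC(=O)c1c(OCc2ccccc2)c(C)c(OC)c(CC2=C(O[Si](C)(C)C(C)(C)C)C(C)=C(O[Si](C(C)C)(C(C)C)C(C)C)CC2)c1OCc1ccccc1
F7 | step 9 | bicyclo[2.2.2]octa-2,5-diene adduct of F6 and 18, racemic | CCCCC(=O)c1c(OCc2ccccc2)c(C)c(OC)c(CC23CCC(O[Si](C(C)C)(C(C)C)C(C)C)(C(C)=C2O[Si](C)(C)C(C)(C)C)C(C(=O)CCC)=C3OC)c1OCc1ccccc1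
F8 | step 13 | target skeleton with O2 and O6 as benzyl ethers, O6' as methyl ether, O2' and O4' free | CCCCC(=O)c1c(OCc2ccccc2)c(C)c(OC)c(Cc2c(OC)c(C(=O)CCC)c(O)c(C)c2O)c1OCc1ccccc1
F9 | step 13 | 2',4'-diacetate of F8 | CCCCC(=O)c1c(OCc2ccccc2)c(C)c(OC)c(Cc2c(OC)c(C(=O)CCC)c(OC(C)=O)c(C)c2OC(C)=O)c1OCc1ccccc1
F10 | step 13 | 2',4'-diacetate of the target | CCCCC(=O)c1c(O)c(C)c(OC)c(Cc2c(O)c(C(=O)CCC)c(OC(C)=O)c(C)c2OC(C)=O)c1O
A1 | alternative 1 | 3-ethoxy-4-(ring B methyl)cyclobut-2-en-1-one, ring B as tribenzyl ether, racemic | CCOC1=CC(=O)C1Cc1c(OCc2ccccc2)c(C)c(OCc2ccccc2)c(C(=O)CCC)c1OCc1ccccc1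
A2 | alternative 1 | 1-(triisopropylsilyloxy)propyne | CC#CO[Si](C(C)C)(C(C)C)C(C)C
A3 | alternative 1 | ring A phenol with O4 free, O2 triisopropylsilyl, O6 ethyl, C1 unsubstituted, ring B tribenzyl ether | Cc1c(O)c(Cc2c(OCc3ccccc3)c(C)c(OCc3ccccc3)c(C(=O)CCC)c2OCc2ccccc2)c(OCC)cc1O[Si](C(C)C)(C(C)C)C(C)C
A4 | alternative 2 | silicon-tethered diyne: (3-ethoxy-1-(ring A)prop-2-yn-1-yl)diisopropyl(prop-1-yn-1-yloxy)silane, ring A with O2 and O6 benzyl, racemic | CCOC#CC(c1c(OC)c(C)c(OCc2ccccc2)c(C(=O)CCCC)c1OCc1ccccc1)[Si](C(C)C)(C(C)C)OC#CC
A5 | alternative 2 | 1-ethoxyhex-1-yn-3-one | CCCC(=O)C#COCC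
A6 | alternative 2 | racemic benzoxasilole with silicon linking O2' to the bridge carbon, O4' and O6' ethyl | CCCC(=O)c1c(OCC)c(C)c2O[Si](C(C)C)(C(C)C)C(c3c(OC)c(C)c(OCc4ccccc4)c(C(=O)CCCC)c3OCc3ccccc3)c2c1OCC
A7 | alternative 3 | 4-methoxy-5-methyl-6-(2-oxohexyl)-3-(ring B methyl)-2H-pyran-2-one, ring B as tribenzyl ether | O=C1OC(CC(=O)CCCC)=C(C)C(OC)=C1Cc1c(OCc2ccccc2)c(C)c(OCc2ccccc2)c(C(=O)CCC)c1OCc1ccccc1
A8 | alternative 3 | target with the three ring B hydroxyls as benzyl ethers | CCCCC(=O)c1c(O)c(C)c(OC)c(Cc2c(OCc3ccccc3)c(C)c(OCc3ccccc3)c(C(=O)CCC)c2OCc2ccccc2)c1O
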